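**Assumption:** marigold-derived all-E (3R,3'R,6'R)-lutein (free diol) is taken as a cheap commercial starting material; the tertiary amine bases only carry a proton and come back as free amines on aqueous work-up.

The target is (3R,3'R,6'R)-lutein 3-O-palmitate 3'-O-myristate: palmitate on the homoallylic 3-OH of the β-ring, myristate on the allylic 3'-OH of the ε-ring, all-E polyene.

## Retrosynthetic overview

1. The full C40 polyene, both six-membered rings and all three stereocentres (3R, 3'R, 6'R) come intact from lutein 1; no ring is formed in the route.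
2. Key disconnection (made first): the allylic C3'–O ester bond, formed by catalyst-controlled site-selective transfer of one myristoyl group from myristic anhydride 2 to O3' of the unprotected diol, giving monoester 3.
3. Last disconnection: the C3–O ester bond, formed from 3 and palmitic anhydride 4 to give the target 5.
4. Order 1 → 3 → 5: no protecting groups, no C–C bond formation, no change at any stereocentre.

## Route

**Step 1**
Reactants: 1 (3R,3'R,6'R)-lutein; 2 myristic anhydride
Product: 3 lutein 3'-O-myristate [(3R,3'R,6'R)-3-hydroxy-β,ε-caroten-3'-yl tetradecanoate]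
Conditions: 2 (1.1 equiv), (R)-2-phenyl-2,3-dihydroimidazo[2,1-b]benzothiazole [(R)-BTM] (10 mol %), iPr2NEt (1.2 equiv), CH2Cl2 (filtered through basic Al2O3), 0 °C, Ar, dark; chromatography on Et3N-deactivated SiO2
Reagents that add atoms: myristic anhydride (2), CCCCCCCCCCCCCC(=O)OC(=O)CCCCCCCCCCCCC
Why: Proposed new method: site-selective O-acylation of an unprotected carotenoid diol by a chiral isothiourea – the N-myristoyl isothiouronium formed from (R)-BTM and 2 transfers its acyl group fastest to a secondary carbinol that carries a C=C directly on the carbinol carbon (the alkene stacks on the cationic benzothiazolium face, the carboxylate acts as general base), which only the allylic 3'-OH offers; in addition the two carbinol centres of lutein are locally quasi-enantiomeric (3'R has the (R)-1-arylethanol topology that (R)-BTM acylates fast, the homoallylic 3-OH has the opposite local sense and no π-group on the carbinol carbon), so both recognition elements send the single myristoyl group to O3', and O-acylation leaves every stereocentre untouched; the closest known reaction type is the isothiourea-catalysed acylative kinetic resolution of benzylic and allylic secondary alcohols, not yet shown for site selection between an allylic and a homoallylic hydroxyl in one molecule or on a carotenoid.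

**Step 2**
Reactants: 3 lutein 3'-O-myristate; 4 palmitic anhydride
Product: 5 lutein 3-O-palmitate 3'-O-myristate [(3R,3'R,6'R)-3'-(tetradecanoyloxy)-β,ε-caroten-3-yl hexadecanoate]
Conditions: 4 (1.5 equiv), 4-(dimethylamino)pyridine (DMAP, 20 mol %), Et3N (2 equiv), CH2Cl2, 0 °C to rt, Ar, dark; chromatography, then crystallisation
Reagents that add atoms: palmitic anhydride (4), CCCCCCCCCCCCCCCC(=O)OC(=O)CCCCCCCCCCCCCCC
Why: DMAP-catalysed acylation with an anhydride (Steglich-type nucleophilic catalysis) of the only remaining, unhindered secondary 3-OH; acylation at oxygen keeps C3 as 3R, and the allylic 3'-ester and the polyene tolerate the acid-free basic medium.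

## Compound list

1 | (3R,3'R,6'R)-lutein, all-E-β,ε-carotene-3,3'-diol | O[C@@H]1CC(C)=C(/C=C/C(C)=C/C=C/C(C)=C/C=C/C=C(C)/C=C/C=C(C)/C=C/[C@H]2C(C)=C[C@H](O)CC2(C)C)C(C)(C)C1 | starting material
2 | myristic (tetradecanoic) anhydride | CCCCCCCCCCCCCC(=O)OC(=O)CCCCCCCCCCCCC | starting material
3 | lutein 3'-O-myristate, (3R,3'R,6'R)-3-hydroxy-β,ε-caroten-3'-yl tetradecanoate | O[C@@H]1CC(C)=C(/C=C/C(C)=C/C=C/C(C)=C/C=C/C=C(C)/C=C/C=C(C)/C=C/[C@H]2C(C)=C[C@H](OC(=O)CCCCCCCCCCCCC)CC2(C)C)C(C)(C)C1 | intermediate
4 | palmitic (hexadecanoic) anhydride | CCCCCCCCCCCCCCCC(=O)OC(=O)CCCCCCCCCCCCCCC | starting material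
5 | lutein 3-O-palmitate 3'-O-myristate, (3R,3'R,6'R), all-E | CCCCCCCCCCCCCCCC(=O)O[C@@H]1CC(C)=C(/C=C/C(C)=C/C=C/C(C)=C/C=C/C=C(C)/C=C/C=C(C)/C=C/[C@H]2C(C)=C[C@H](OC(=O)CCCCCCCCCCCCC)CC2(C)C)C(C)(C)C1 | target

## Step count and risks

Total step count: 2. Longest linear sequence: 2.

The route has only two steps, so both are ranked; there is no third step to name.

**1. Step 1 (the proposed new step), most likely to fail.** The risks are too little site selectivity (3-O-myristate regioisomer, dimyristate) or slow turnover because the recognised alkene is an isolated trisubstituted C=C and not an arene. The regioisomer must be removed at 3, since it would lead to an isomer of 5. The regiochemistry of 3 can be read from the 1H NMR spectrum: the allylic H-3' moves downfield on acylation while H-3 stays at the carbinol position. Zeaxanthin in technical lutein has no allylic OH and should stay behind as the diol.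

Fallback, known chemistry only, setting out from 1 and coming back at 5: the two hydroxyls are told apart by oxidation state instead of by a catalyst. Activated MnO2 (CH2Cl2, rt, dark) oxidises only the allylic 3'-OH of 1 and gives (3R,6'R)-3-hydroxy-β,ε-caroten-3'-one (3'-oxolutein) F1. The single remaining hydroxyl is acylated with 4 (pyridine, 5 mol % DMAP, CH2Cl2, 0 °C; kept weakly basic because H-6' is γ to the enone carbonyl) to give 3'-oxolutein 3-O-palmitate F2. Luche 1,2-reduction (NaBH4, CeCl3·7H2O, THF/MeOH, −20 °C) gives the two C3' epimers, lutein 3-O-palmitate F3 (3'R) and 3'-epilutein 3-O-palmitate F4 (3'S). They are separated on silica, and F4 is returned to F2 with MnO2. F3 is then acylated at the allylic 3'-OH with 2 (DMAP, Et3N, CH2Cl2, 0 °C) to give 5. This costs four steps instead of two.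

**2. Step 2.** The risks are E/Z isomerisation of the polyene, loss or scrambling of the allylic 3'-ester under DMAP and amine, and difficult removal of excess fatty material from the very lipophilic product.

Fallback, setting out from 3 and coming back at 5: replace chemical acyl transfer by biocatalytic transesterification. Treat 3 with vinyl palmitate (3 equiv) and immobilised Candida antarctica lipase B (Novozym 435) in dry toluene at 45 °C over 4 Å molecular sieves in the dark. The enol ester makes the acyl transfer irreversible, no base or nucleophilic catalyst is present, and the enzyme is filtered off. This fallback makes no new compound (F0).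

## Further compounds

F1 | step 1 | (3R,6'R)-3-hydroxy-β,ε-caroten-3'-one (3'-oxolutein) | O[C@@H]1CC(C)=C(/C=C/C(C)=C/C=C/C(C)=C/C=C/C=C(C)/C=C/C=C(C)/C=C/[C@H]2C(C)=CC(=O)CC2(C)C)C(C)(C)C1
F2 | step 1 | 3'-oxolutein 3-O-palmitate, (3R,6'R)-3'-oxo-β,ε-caroten-3-yl hexadecanoate | CCCCCCCCCCCCCCCC(=O)O[C@@H]1CC(C)=C(/C=C/C(C)=C/C=C/C(C)=C/C=C/C=C(C)/C=C/C=C(C)/C=C/[C@H]2C(C)=CC(=O)CC2(C)C)C(C)(C)C1
F3 | step 1 | lutein 3-O-palmitate, (3R,3'R,6'R)-3'-hydroxy-β,ε-caroten-3-yl hexadecanoate | CCCCCCCCCCCCCCCC(=O)O[C@@H]1CC(C)=C(/C=C/C(C)=C/C=C/C(C)=C/C=C/C=C(C)/C=C/C=C(C)/C=C/[C@H]2C(C)=C[C@H](O)CC2(C)C)C(C)(C)C1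
F4 | step 1 | 3'-epilutein 3-O-palmitate, (3R,3'S,6'R)-3'-hydroxy-β,ε-caroten-3-yl hexadecanoate | CCCCCCCCCCCCCCCC(=O)O[C@@H]1CC(C)=C(/C=C/C(C)=C/C=C/C(C)=C/C=C/C=C(C)/C=C/C=C(C)/C=C/[C@H]2C(C)=C[C@@H](O)CC2(C)C)C(C)(C)C1
F0 | step 2 | none | none
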